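In ring B the fully substituted C8=C9 double bond lies next to the all-carbon quaternary centre C10, and C6, para to C9, is oxygenated. This is the pattern left by a cycloaddition between a 2-silyloxydiene and a 2-butynoate, so the route cuts C7–C8 and C9–C10. One intermolecular Diels–Alder reaction closes ring B, sets C10, installs C8=C9 with its methyl group, brings in C11 as an ester and leaves C6 as a masked ketone. The diene is an enantiopure ring A cyclohexene (C5=C10). It carries a 1-silyloxyvinyl group on C5, the C10 methyl, an equatorial C2 silyl ether and the C4 methyl/silyloxymethyl pair. C6 is later reduced by electron transfer, and the butenolide arrives by B-alkyl Suzuki coupling.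

Key step: step 9

Numbering: the labdane numbering of the target is used for every intermediate. β is the face of the C10 methyl group and α the face of the C5 hydrogen. TBS = tert-butyldimethylsilyl.

Assumption: the sense of induction of lithium (S,S)-bis(1-phenylethyl)amide on ketone 4 is taken to follow that known for 4-substituted cyclohexanones. If it is opposite, the equally available (R,R)-amine is used and nothing else changes.

Step 1
Reactants: 1 2,6-dimethylhydroquinone
Product: 2 all-cis-2,6-dimethylcyclohexane-1,4-diol (meso)
Conditions: H2 (60 bar), 5% Rh/Al2O3, iPrOH, 60 °C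
Reagents that add atoms: none
Why: Heterogeneous arene hydrogenation over rhodium delivers all hydrogens to the adsorbed face and should give mainly the all-cis meso diol, and the hydroquinone is the proper entry because the related benzoquinone would merely aromatise to it under reducing conditions instead of stopping at a saturated diketone.

Step 2
Reactants: 2 all-cis-2,6-dimethylcyclohexane-1,4-diol
Product: 3 all-cis-4-(tert-butyldimethylsilyloxy)-2,6-dimethylcyclohexan-1-ol (meso)
Conditions: TBSCl (1.05 equiv), imidazole, CH2Cl2/DMF, 0 °C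
Reagents that add atoms: tert-butyldimethylsilyl chloride, CC(C)(C)[Si](C)(C)Cl
Why: Sterically controlled monosilylation, since in the chair with both methyl groups equatorial the future C2 hydroxyl is equatorial and unflanked whereas the other hydroxyl is axial and sits between two methyl-bearing carbons.

Step 3
Reactants: 3 all-cis-4-(tert-butyldimethylsilyloxy)-2,6-dimethylcyclohexan-1-ol
Product: 4 cis,cis-4-(tert-butyldimethylsilyloxy)-2,6-dimethylcyclohexan-1-one (meso with all three substituents equatorial)
Conditions: Dess–Martin periodinane, CH2Cl2, rt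
Reagents that add atoms: none
Why: Dess–Martin oxidation converts the hindered axial carbinol into the C5 ketone under neutral conditions, and the two epimerisable methyl-bearing carbons already hold the stable cis-diequatorial arrangement.

Step 4
Reactants: 4 meso ketone; 5 formaldehyde (monomer from cracked paraformaldehyde)
Product: 7 (2R,4R,6S)-4-(tert-butyldimethylsilyloxy)-2-(hydroxymethyl)-2,6-dimethylcyclohexan-1-one (4β-CH2OH trans to 2α-OTBS), via lithium enolate 6 (not isolated)
Conditions: (S,S)-bis(1-phenylethyl)amine, n-BuLi, LiCl, THF, −78 °C; CH2O gas, −78 °C; H2O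
Reagents that add atoms: none
Why: Enantioselective deprotonation of a meso ketone by a C2-symmetric chiral lithium amide removes one of the two enantiotopic axial α-hydrogens and thereby fixes the absolute configuration (C2 becomes a true stereocentre), and the aldol hydroxymethylation then proceeds by axial attack on the β face of the half-chair enolate whose OTBS and C10 methyl groups stay equatorial, which sets quaternary C4 with CH2OH trans to the C2 silyl ether.

Step 5
Reactants: 7 hydroxymethyl ketone
Product: 8 (2R,4R,6S)-4-(tert-butyldimethylsilyloxy)-2-(tert-butyldimethylsilyloxymethyl)-2,6-dimethylcyclohexan-1-one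
Conditions: TBSCl, imidazole, DMF, rt
Reagents that add atoms: tert-butyldimethylsilyl chloride, CC(C)(C)[Si](C)(C)Cl
Why: Standard silyl ether formation under weakly basic conditions that do not trigger retro-aldol loss of formaldehyde, and the bulky group on axial C19 later shields the β face of the diene.

Step 6
Reactants: 8 bis-TBS ketone
Product: 10 ring A enol triflate (C5-OTf on the tetrasubstituted C5=C10 alkene; 2α-OTBS; 4α-CH3; 4β-CH2OTBS), via potassium enolate 9 (not isolated)
Conditions: KHMDS, THF, −78 to 0 °C; PhNTf2, 0 °C to rt; H2O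
Reagents that add atoms: N-phenylbis(trifluoromethanesulfonimide), O=S(=O)(N(c1ccccc1)S(=O)(=O)C(F)(F)F)C(F)(F)F
Why: Enol triflate formation is regiospecific because C4 is quaternary and the ketone can enolise only towards C10, and O-sulfonylation fixes the C5=C10 alkene while erasing the auxiliary C10 stereocentre.

Step 7
Reactants: 10 ring A enol triflate; 11 tributyl(1-ethoxyvinyl)stannane
Product: 13 ring A methyl ketone (C5 acetyl on C5=C10; 2α-OTBS; 4β-CH2OTBS), via ethoxydiene 12 (not isolated)
Conditions: Pd(PPh3)4 (10 mol %), CuCl, LiCl, DMSO, 60 °C; then 1 M HCl, THF, 0 °C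
Reagents that add atoms: water, O
Why: The CuCl/LiCl-accelerated Stille coupling devised for congested vinyl triflates and 1-substituted vinylstannanes joins C5 to C6, and the resulting 2-ethoxydiene is protonated at C7 and hydrolysed by dilute acid much faster than the TBS ethers are attacked.

Step 8
Reactants: 13 ring A methyl ketone
Product: 14 ring A silyloxydiene (C7H2=C6(OTBS)–C5=C10(CH3); 2α-OTBS; 4α-CH3; 4β-CH2OTBS)
Conditions: TBSOTf, Et3N, CH2Cl2, 0 °C
Reagents that add atoms: tert-butyldimethylsilyl trifluoromethanesulfonate, CC(C)(C)[Si](C)(C)OS(=O)(=O)C(F)(F)F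
Why: Soft enolisation with a silyl triflate and an amine removes a proton of the C7 methyl group because the twisted acetyl group leaves the γ-hydrogens unactivated, and TBS is chosen so that the enol ether survives a long pressure run yet remains the only silyl group released later by buffered fluoride.

Step 9
Reactants: 14 ring A silyloxydiene; 15 methyl but-2-ynoate
Product: 16 bicyclic 1,4-diene (C9 methyl ester on C8=C9; C5=C6 TBS enol ether; 10β-CH3; 2α-OTBS; 4β-CH2OTBS)
Conditions: 15 (10 equiv), BHT (1 mol %), CH2Cl2, 13 kbar, 60 °C
Reagents that add atoms: none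
Why: This is a normal-electron-demand, concerted but asynchronous [4+2] cycloaddition in which the bond from the unhindered nucleophilic terminus C7 to the ynoate β-carbon C8 runs ahead of the bond between fully substituted C10 and the ester-bearing C9. The closest known reactions are Diels–Alder additions of 2-silyloxydienes to acetylenic esters and of 1-vinyl-2,6,6-trimethylcyclohexenes to acetylenic esters, so only the substrate is new. Ring B is the only ring closed, as a six-membered ring by intermolecular cycloaddition across C7 and C10, and it emerges as a 1,4-cyclohexadiene holding C8=C9 and the C5=C6 silyl enol ether. C10 is the only new stereocentre (a linear alkyne raises no endo/exo question) and ring A controls it: the equatorial C2 silyl ether locks the half-chair in which the C4 CH2OTBS group is pseudoaxial on the β face, so the ynoate adds from the α face and the C10 methyl is pushed β, cis to C19. The required regiochemistry (ester carbon bonded to C10, C6 and C9 para) is secured because the C6 silyloxy donor and the alkyl groups on C10 both place the largest HOMO coefficient on C7, which matches the ynoate β-carbon. Pressure replaces strong heating because the large negative activation volume speeds the hindered cycloaddition, whereas the 1,5-hydrogen shift from the inward-pointing C10 methyl group and thermal loss of silicon are not accelerated.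

Step 10
Reactants: 16 bicyclic 1,4-diene ester
Product: 17 C11 allylic alcohol with the C5=C6 TBS enol ether intact
Conditions: DIBAL-H (3 equiv), CH2Cl2, −78 to 0 °C; aqueous work-up
Reagents that add atoms: none
Why: DIBAL-H 1,2-reduction of the unsaturated ester leaves silyl ethers and the silyl enol ether untouched, and removing the ester before the ketone is unmasked takes away the vinylogous acidification of C7 that would invite migration of C8=C9.

Step 11
Reactants: 17 allylic alcohol
Product: 18 trans-fused C6 ketone (5α-H; C11-OH; 2α-OTBS; 4β-CH2OTBS)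
Conditions: TBAF (1.1 equiv), AcOH (1.3 equiv), THF, −20 to 0 °C
Reagents that add atoms: none
Why: Buffered fluoride cleaves the silyl enol ether far faster than the alkyl TBS ethers because an enolate is the better leaving group, C5 is then protonated from the α face opposite to axial C19 and C20 to give the trans ring fusion that is also the stable one, and the acetic acid buffer keeps C8=C9 out of conjugation.

Step 12
Reactants: 18 trans-fused C6 ketone
Product: 19 6α,11-diol (equatorial 6α-OH; 2α-OTBS; 4β-CH2OTBS)
Conditions: SmI2 (4 equiv), H2O (excess), THF, 0 °C to rt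
Reagents that add atoms: none
Why: Hydride reagents would approach C6 from the open α face and give the axial 6β-alcohol because C19 and C20 block the β face, so a ketyl (single-electron) reduction with SmI2–H2O is used, in which the bulky samarium-bound oxygen settles in the uncongested equatorial α position before protonation and sets the 6α-alcohol, while the isolated alkene, the allylic alcohol and the silyl ethers are inert.

Step 13
Reactants: 19 6α,11-diol
Product: 20 C11 enal with free 6α-OH
Conditions: MnO2 (20 equiv), CH2Cl2, rt
Reagents that add atoms: none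
Why: Manganese dioxide oxidation is selective for the allylic primary alcohol and leaves the non-allylic secondary 6α-hydroxyl untouched.

Step 14
Reactants: 20 enal
Product: 21 C9 vinyl diene (C8=C9–C11H=C12H2) with free 6α-OH
Conditions: Ph3PCH3Br (4 equiv), KOtBu (3.8 equiv), THF, 0 °C to rt
Reagents that add atoms: methyltriphenylphosphonium bromide, C[P+](c1ccccc1)(c1ccccc1)c1ccccc1.[Br-]
Why: Wittig methylenation is reliable on hindered enals of the β-cyclocitral type, and the excess ylide covers the transient deprotonation of the 6α-hydroxyl.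

Step 15
Reactants: 21 C9 vinyl diene; 22 4-bromofuran-2(5H)-one
Product: 24 2,19-bis-TBS ether of the target, via alkylborane 23 (not isolated)
Conditions: 9-BBN-H (2.5 equiv), THF, rt; then 22, PdCl2(dppf) (5 mol %), AsPh3 (5 mol %), Cs2CO3, DMF/H2O, rt to 40 °C
Reagents that add atoms: none
Why: 9-BBN hydroborates only the terminal vinyl group at C12 (the tetrasubstituted C8=C9 is inert and the hydroxyl is merely borylated reversibly), and the B-alkyl Suzuki–Miyaura coupling with a β-bromobutenolide then forms C12–C13 and delivers the complete side chain in one operation.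

Step 16
Reactants: 24 2,19-bis-TBS ether
Product: 25 target 2α,6α,19-trihydroxylabda-8,13-dien-15,16-olide
Conditions: 48% aq HF, MeCN, 0 °C to rt
Reagents that add atoms: none
Why: Global desilylation with acidic fluoride frees the C2 and C19 hydroxyls without the basic conditions that could isomerise the butenolide, and no stereocentre is affected.

Compound list
1 | 2,6-dimethylhydroquinone | Cc1cc(O)cc(C)c1O | starting material
2 | all-cis-2,6-dimethylcyclohexane-1,4-diol (meso) | O[C@@H]1[C@H](C)C[C@H](O)C[C@@H]1C | intermediate
3 | all-cis-4-(tert-butyldimethylsilyloxy)-2,6-dimethylcyclohexan-1-ol (meso) | O[C@@H]1[C@H](C)C[C@H](O[Si](C)(C)C(C)(C)C)C[C@@H]1C | intermediate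
4 | cis,cis-4-(tert-butyldimethylsilyloxy)-2,6-dimethylcyclohexan-1-one (meso) | O=C1[C@H](C)C[C@H](O[Si](C)(C)C(C)(C)C)C[C@@H]1C | intermediate
5 | formaldehyde (from paraformaldehyde) | C=O | starting material
6 | lithium enolate (C4=C5) of 4 | [Li]OC1=C(C)C[C@H](O[Si](C)(C)C(C)(C)C)C[C@@H]1C | intermediate
7 | (2R,4R,6S)-4-(tert-butyldimethylsilyloxy)-2-(hydroxymethyl)-2,6-dimethylcyclohexan-1-one | O=C1[C@@](C)(CO)C[C@H](O[Si](C)(C)C(C)(C)C)C[C@@H]1C | intermediate
8 | (2R,4R,6S)-4-(tert-butyldimethylsilyloxy)-2-(tert-butyldimethylsilyloxymethyl)-2,6-dimethylcyclohexan-1-one | O=C1[C@@](C)(CO[Si](C)(C)C(C)(C)C)C[C@H](O[Si](C)(C)C(C)(C)C)C[C@@H]1C | intermediate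
9 | potassium enolate (C5=C10) of 8 | [K]OC1=C(C)C[C@@H](O[Si](C)(C)C(C)(C)C)C[C@]1(C)CO[Si](C)(C)C(C)(C)C | intermediate
10 | ring A enol triflate | O=S(=O)(OC1=C(C)C[C@@H](O[Si](C)(C)C(C)(C)C)C[C@]1(C)CO[Si](C)(C)C(C)(C)C)C(F)(F)F | intermediate
11 | tributyl(1-ethoxyvinyl)stannane | CCCC[Sn](CCCC)(CCCC)C(=C)OCC | starting material
12 | ring A 2-ethoxydiene | C=C(OCC)C1=C(C)C[C@@H](O[Si](C)(C)C(C)(C)C)C[C@]1(C)CO[Si](C)(C)C(C)(C)C | intermediate
13 | ring A methyl ketone (1-acetyl-2-methylcyclohexene) | CC(=O)C1=C(C)C[C@@H](O[Si](C)(C)C(C)(C)C)C[C@]1(C)CO[Si](C)(C)C(C)(C)C | intermediate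
14 | ring A 1-(1-silyloxyvinyl)-2-methylcyclohexene (Diels–Alder diene) | C=C(O[Si](C)(C)C(C)(C)C)C1=C(C)C[C@@H](O[Si](C)(C)C(C)(C)C)C[C@]1(C)CO[Si](C)(C)C(C)(C)C | intermediate
15 | methyl but-2-ynoate | CC#CC(=O)OC | starting material
16 | bicyclic 1,4-diene with C9 ester and C6 silyl enol ether | CC1=C(C(=O)OC)[C@@]2(C)C[C@@H](O[Si](C)(C)C(C)(C)C)C[C@](C)(CO[Si](C)(C)C(C)(C)C)C2=C(O[Si](C)(C)C(C)(C)C)C1 | intermediate
17 | C11 allylic alcohol with C6 silyl enol ether | CC1=C(CO)[C@@]2(C)C[C@@H](O[Si](C)(C)C(C)(C)C)C[C@](C)(CO[Si](C)(C)C(C)(C)C)C2=C(O[Si](C)(C)C(C)(C)C)C1 | intermediate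
18 | trans-fused C6 ketone with C11 alcohol | CC1=C(CO)[C@@]2(C)C[C@@H](O[Si](C)(C)C(C)(C)C)C[C@](C)(CO[Si](C)(C)C(C)(C)C)[C@@H]2C(=O)C1 | intermediate
19 | 6α,11-diol | CC1=C(CO)[C@@]2(C)C[C@@H](O[Si](C)(C)C(C)(C)C)C[C@](C)(CO[Si](C)(C)C(C)(C)C)[C@@H]2[C@@H](O)C1 | intermediate
20 | C11 enal with 6α-OH | CC1=C(C=O)[C@@]2(C)C[C@@H](O[Si](C)(C)C(C)(C)C)C[C@](C)(CO[Si](C)(C)C(C)(C)C)[C@@H]2[C@@H](O)C1 | intermediate
21 | C9 vinyl diene with 6α-OH | CC1=C(C=C)[C@@]2(C)C[C@@H](O[Si](C)(C)C(C)(C)C)C[C@](C)(CO[Si](C)(C)C(C)(C)C)[C@@H]2[C@@H](O)C1 | intermediate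
22 | 4-bromofuran-2(5H)-one | O=C1C=C(Br)CO1 | starting material
23 | C12 9-BBN alkylborane (6-O borinate) | CC1=C(CCB3C4CCCC3CCC4)[C@@]2(C)C[C@@H](O[Si](C)(C)C(C)(C)C)C[C@](C)(CO[Si](C)(C)C(C)(C)C)[C@@H]2[C@@H](OB3C4CCCC3CCC4)C1 | intermediate
24 | 2,19-bis-TBS ether of the target | CC1=C(CCC2=CC(=O)OC2)[C@@]2(C)C[C@@H](O[Si](C)(C)C(C)(C)C)C[C@](C)(CO[Si](C)(C)C(C)(C)C)[C@@H]2[C@@H](O)C1 | intermediate
25 | 2α,6α,19-trihydroxylabda-8,13-dien-15,16-olide (CNP0387838.1) | CC1=C(CCC2=CC(=O)OC2)[C@@]2(C)C[C@@H](O)C[C@](C)(CO)[C@@H]2[C@@H](O)C1 | target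

Total step count: 16. Longest linear sequence: 16 steps (1 to 25); all coupling partners are purchased.

Steps most likely to fail

Step 9 (Diels–Alder).
- What may go wrong: the twisted diene, whose C10 terminus is fully substituted and carries an inward-pointing methyl group, may react too slowly with the weak dienophile. Sigmatropic hydrogen shift or loss of the enol silyl group could then take over, and facial discrimination at C10 may be incomplete.
- Fallback: it sets out from 14 and comes back to the route at 17.
  - The acetylenic ester is replaced by commercial ethyl buta-2,3-dienoate. Its ester-conjugated allene double bond is a much more reactive two-carbon partner of the same polarity.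
  - Cycloaddition in toluene at 80–110 °C should give the 8(17)-exomethylene C9 ethyl ester F1 (C9 epimers, of no consequence).
  - DBU then moves the double bond into the tetrasubstituted, ester-conjugated C8=C9 position to give the ethyl ester analogue of 16 F2.
  - DIBAL-H converts this into 17.

Step 4 (desymmetrising hydroxymethylation).
- What may go wrong: discrimination between the two enantiotopic axial hydrogens may be incomplete, the facial preference in the aldol addition of the very reactive formaldehyde may be modest, and retro-aldol cleavage may occur on work-up.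
- Fallback: it sets out from 4 and comes back at 7, replacing asymmetric deprotonation by a classical resolution.
  - LDA and formaldehyde give the racemic hydroxymethyl ketone F3.
  - Acylation with (1S)-camphanic chloride (pyridine, DMAP) gives two diastereomeric esters.
  - The camphanate of 7 F4 is separated by crystallisation or chromatography from the camphanate of the mirror-image ketone F5, which is discarded.
  - Mild methanolysis of the wanted ester (K2CO3, MeOH, 0 °C) returns enantiopure 7.

Step 12 (C6 reduction).
- What may go wrong: basic samarium species may enolise the β,γ-unsaturated ketone, so that C8=C9 migrates into conjugation, or the preference for the equatorial alcohol may be incomplete.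
- Fallback: it sets out from 17 and comes back at 25. C6 stays masked to the end, and electron transfer is replaced by hydroxyl-directed hydride delivery.
  - 17 is oxidised with MnO2 to the enal with intact silyl enol ether F6.
  - This is methylenated with Ph3P=CH2 to the triene F7.
  - The triene is hydroborated with 9-BBN to the alkylborane F8 and coupled with 22 under the conditions of step 15 to the tris-TBS butenolide F9.
  - Aqueous HF removes all three silyl groups and, by α-face protonation at C5, gives the trans-fused 6-oxo-2α,19-diol F10.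
  - Me4NBH(OAc)3 in MeCN/AcOH (Saksena–Evans reduction) then binds to the axial C19 hydroxyl and delivers hydride intramolecularly to the β face of C6. This gives 25 directly, and the butenolide is inert to this reagent.

Further compounds
F1 | step 9 | 8(17)-exomethylene C9 ethyl ester cycloadduct (C9 unassigned) | C=C1C(C(=O)OCC)[C@@]2(C)C[C@@H](O[Si](C)(C)C(C)(C)C)C[C@](C)(CO[Si](C)(C)C(C)(C)C)C2=C(O[Si](C)(C)C(C)(C)C)C1
F2 | step 9 | ethyl ester analogue of 16 | CC1=C(C(=O)OCC)[C@@]2(C)C[C@@H](O[Si](C)(C)C(C)(C)C)C[C@](C)(CO[Si](C)(C)C(C)(C)C)C2=C(O[Si](C)(C)C(C)(C)C)C1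
F3 | step 4 | racemic hydroxymethyl ketone (7 and its mirror image) | O=C1[C@@](C)(CO)C[C@H](O[Si](C)(C)C(C)(C)C)C[C@@H]1C.O=C1[C@](C)(CO)C[C@@H](O[Si](C)(C)C(C)(C)C)C[C@H]1C
F4 | step 4 | (1S)-camphanate of 7 | O=C1[C@@](C)(COC(=O)[C@@]23CC[C@@](C)(C(=O)O2)C3(C)C)C[C@H](O[Si](C)(C)C(C)(C)C)C[C@@H]1C
F5 | step 4 | (1S)-camphanate of the mirror image of 7 | O=C1[C@](C)(COC(=O)[C@@]23CC[C@@](C)(C(=O)O2)C3(C)C)C[C@@H](O[Si](C)(C)C(C)(C)C)C[C@H]1C
F6 | step 12 | C11 enal with intact C6 silyl enol ether | CC1=C(C=O)[C@@]2(C)C[C@@H](O[Si](C)(C)C(C)(C)C)C[C@](C)(CO[Si](C)(C)C(C)(C)C)C2=C(O[Si](C)(C)C(C)(C)C)C1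
F7 | step 12 | C9 vinyl triene with C6 silyl enol ether | CC1=C(C=C)[C@@]2(C)C[C@@H](O[Si](C)(C)C(C)(C)C)C[C@](C)(CO[Si](C)(C)C(C)(C)C)C2=C(O[Si](C)(C)C(C)(C)C)C1
F8 | step 12 | C12 9-BBN alkylborane with C6 silyl enol ether | CC1=C(CCB3C4CCCC3CCC4)[C@@]2(C)C[C@@H](O[Si](C)(C)C(C)(C)C)C[C@](C)(CO[Si](C)(C)C(C)(C)C)C2=C(O[Si](C)(C)C(C)(C)C)C1
F9 | step 12 | tris-TBS butenolide with C6 silyl enol ether | CC1=C(CCC3=CC(=O)OC3)[C@@]2(C)C[C@@H](O[Si](C)(C)C(C)(C)C)C[C@](C)(CO[Si](C)(C)C(C)(C)C)C2=C(O[Si](C)(C)C(C)(C)C)C1
F10 | step 12 | trans-fused 6-oxo-2α,19-diol butenolide | CC1=C(CCC3=CC(=O)OC3)[C@@]2(C)C[C@@H](O)C[C@](C)(CO)[C@@H]2C(=O)C1
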